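**Plan**
- Retrosynthesis: the two isobutyrate C–O bonds and the silyl ether are cut first, then the side-chain CH=CH bond (cross-metathesis) and the allyl–vinyl C–C bond at the former isopropenyl methyl. Next comes the ring bond between the alkene carbon and the carbinol carbon, and last the enal C=C and the isopropenyl–C bond of an acyclic chain.
- Enabling feature: in the six-membered ring the CH(OH) carbon (C6) is bonded to the ring-alkene carbon C1 that carries the CH2O-isobutyrate carbon. With that carbon as CHO, C1 is the α-carbon of an enal next to a carbinol, the retron of an intramolecular Morita–Baylis–Hillman reaction of a hept-2-enedial.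
- Forward: a δ-lactone carrying the isopropenyl stereocentre is opened and extended to enal-aldehyde 9, and the only ring is closed in step 6. The isopropenyl methyl is then chlorinated and vinylated, the aldehyde reduced, the side chain joined by cross-metathesis, both primary alcohols acylated together, and the silyl ether removed.
- Stereochemistry: ring C4 comes from the Rh/(R)-BINAP 1,4-addition; ring C6 from the proline-controlled closure (cis to the C4 substituent); the tertiary carbinol from a Pd-catalysed dynamic kinetic asymmetric opening of isoprene monoepoxide; the E alkene from the metathesis.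

Key step: step 6

Assumption: D-proline (step 6) and the (S,S) ligand (step 11) are written as the catalyst enantiomers taken to give the (6S) carbinol and the (R) diol; if either sense of induction proves opposite on these substrates, the antipodal catalyst is used and nothing else changes.

**Route**

Step 1
Reactants: 1 5,6-dihydro-2H-pyran-2-one; 2 isopropenylboronic acid pinacol ester
Product: 3 (4R)-4-(prop-1-en-2-yl)tetrahydro-2H-pyran-2-one
Conditions: 2 (2 equiv), Rh(acac)(C2H4)2 (3 mol %), (R)-BINAP (3.3 mol %), dioxane/H2O 10:1, 100 °C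
Reagents that add atoms: none
Why: Hayashi–Miyaura rhodium-catalysed asymmetric 1,4-addition of an alkenylboron reagent to an α,β-unsaturated δ-lactone: the (R)-BINAP complex of monovalent rhodium shields one enoate face, so the isopropenyl group should be delivered to C4 with the R configuration, the mirror image of the S lactone expected from (S)-BINAP.

Step 2
Reactants: 3 (4R)-4-(prop-1-en-2-yl)tetrahydro-2H-pyran-2-one
Product: 4 (4R)-4-(prop-1-en-2-yl)tetrahydro-2H-pyran-2-ol (both anomers)
Conditions: iBu2AlH (1.1 equiv), CH2Cl2, −78 °C; aq. KNaC4H4O6 work-up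
Reagents that add atoms: none
Why: Partial reduction of a lactone to the lactol with iBu2AlH, whose tetrahedral aluminate persists at −78 °C until work-up; the C4 stereocentre is not involved.

Step 3
Reactants: 4 (4R)-4-(prop-1-en-2-yl)tetrahydro-2H-pyran-2-ol
Product: 6 (3S)-3-(prop-1-en-2-yl)hex-5-en-1-ol, via hydroxy aldehyde 5 (not isolated)
Conditions: Ph3PCH3Br (3 equiv), KOtBu (2.9 equiv), THF, 0 °C to rt
Reagents that add atoms: methyltriphenylphosphonium bromide, C[P+](c1ccccc1)(c1ccccc1)c1ccccc1.[Br-]
Why: Wittig methylenation of a lactol through its open-chain tautomer 5, with excess ylide compensating for the alkoxide; the stereocentre is β to the carbonyl and cannot epimerise.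

Step 4
Reactants: 6 (3S)-3-(prop-1-en-2-yl)hex-5-en-1-ol
Product: 7 (3S)-3-(prop-1-en-2-yl)hex-5-enal
Conditions: Dess–Martin periodinane (1.2 equiv), CH2Cl2, 0 °C to rt
Reagents that add atoms: none
Why: Dess–Martin oxidation of a primary alcohol to the aldehyde under near-neutral conditions that leave both alkenes and the β-stereocentre untouched.

Step 5
Reactants: 7 (3S)-3-(prop-1-en-2-yl)hex-5-enal; 8 crotonaldehyde
Product: 9 (2E,5S)-5-(prop-1-en-2-yl)hept-2-enedial
Conditions: 8 (5 equiv), second-generation Hoveyda–Grubbs catalyst RuCl2(H2IMes)(=CH-C6H4-2-OiPr) (3 mol %), CH2Cl2, 40 °C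
Reagents that add atoms: none
Why: Olefin cross-metathesis of the terminal monosubstituted alkene with crotonaldehyde; the 1,1-disubstituted isopropenyl alkene is too hindered to engage (ring closure onto it would need a cyclobutene) and the E enal is the thermodynamic product.

Step 6
Reactants: 9 (2E,5S)-5-(prop-1-en-2-yl)hept-2-enedial
Product: 10 (4S,6S)-6-hydroxy-4-(prop-1-en-2-yl)cyclohex-1-ene-1-carbaldehyde
Conditions: D-proline (20 mol %), imidazole (20 mol %), MeCN (0.05 M), 0 °C
Reagents that add atoms: none
Why: D-Proline condenses with the enal of 9 to an iminium ion, imidazole adds to its β-carbon (C3), and the enamine so formed attacks the tethered C7 aldehyde through C2; β-elimination of imidazole and hydrolysis return both catalysts and the conjugated enal (amine-catalysed intramolecular Morita–Baylis–Hillman reaction, the closest known case being the proline/imidazole cyclisation of hept-2-enedials to 6-hydroxycyclohex-1-enecarbaldehydes). The single ring closes in a 6-exo-trig (enolexo) aldol mode, C2 adding to the exocyclic C7=O. The new carbinol centre C6 is set by the proline unit, whose carboxylic acid hydrogen-bonds the aldehyde oxygen and so selects the face attacked, within a chair-like transition state that keeps the C5 isopropenyl group equatorial and should reinforce the cis (4S,6S) isomer. The step needs C–C bond formation at the enal α-carbon in preference to intermolecular aldol chemistry: the alternative intramolecular enamine additions (C6 onto C3 or onto C1) would require a four-membered ring or an E alkene inside a six-membered ring, and dilution disfavours oligomers. The C5 stereocentre is β to the C7 carbonyl and remote from the enal, so neither enamine nor dienamine formation can epimerise it.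

Step 7
Reactants: 10 (4S,6S)-6-hydroxy-4-(prop-1-en-2-yl)cyclohex-1-ene-1-carbaldehyde
Product: 11 (4S,6S)-6-[(tert-butyldimethylsilyl)oxy]-4-(prop-1-en-2-yl)cyclohex-1-ene-1-carbaldehyde
Conditions: TBSCl (1.3 equiv), imidazole (2.5 equiv), DMF, rt
Reagents that add atoms: tert-butyldimethylsilyl chloride, CC(C)(C)[Si](C)(C)Cl
Why: Silylation of a secondary allylic alcohol removes the hydroxyl that, being cis-1,3 to the isopropenyl group, could trap the chloronium ion of step 8 as a bridged (pinol-type) ether, and it later confines acylation to the primary alcohols.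

Step 8
Reactants: 11 (4S,6S)-6-[(tert-butyldimethylsilyl)oxy]-4-(prop-1-en-2-yl)cyclohex-1-ene-1-carbaldehyde
Product: 12 (4S,6S)-6-[(tert-butyldimethylsilyl)oxy]-4-(3-chloroprop-1-en-2-yl)cyclohex-1-ene-1-carbaldehyde
Conditions: Ca(OCl)2 (0.7 equiv), solid CO2 in portions, CH2Cl2/H2O, 0 °C
Reagents that add atoms: calcium hypochlorite, [Ca+2].[O-]Cl.[O-]Cl
Why: Ene-type allylic chlorination of an isopropenyl group by HOCl generated in situ, the reaction that turns carvone into 10-chlorocarvone: the electron-rich 1,1-disubstituted alkene reacts while the formyl-conjugated ring alkene is deactivated, and proton loss from the methyl group leaves the C4 stereocentre intact.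

Step 9
Reactants: 12 (4S,6S)-6-[(tert-butyldimethylsilyl)oxy]-4-(3-chloroprop-1-en-2-yl)cyclohex-1-ene-1-carbaldehyde
Product: 13 (4S,6S)-6-[(tert-butyldimethylsilyl)oxy]-4-(penta-1,4-dien-2-yl)cyclohex-1-ene-1-carbaldehyde
Conditions: Bu3SnCH=CH2 (1.2 equiv), Pd2(dba)3 (2.5 mol %), P(2-furyl)3 (10 mol %), THF, 55 °C
Reagents that add atoms: tributyl(vinyl)stannane, C=C[Sn](CCCC)(CCCC)CCCC
Why: Stille coupling of an allylic chloride with a vinylstannane through a 2-substituted π-allyl complex of divalent palladium whose two termini are equivalent, so only one skipped diene can form, under neutral conditions that tolerate the enal and the silyl ether.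

Step 10
Reactants: 13 (4S,6S)-6-[(tert-butyldimethylsilyl)oxy]-4-(penta-1,4-dien-2-yl)cyclohex-1-ene-1-carbaldehyde
Product: 14 [(4S,6S)-6-[(tert-butyldimethylsilyl)oxy]-4-(penta-1,4-dien-2-yl)cyclohex-1-en-1-yl]methanol
Conditions: NaBH4 (1.1 equiv), CeCl3·7H2O (1.1 equiv), MeOH, −40 °C
Reagents that add atoms: none
Why: Luche 1,2-reduction of the enal to the primary allylic alcohol; no stereocentre is formed and the alkenes are not touched.

Step 11
Reactants: 15 2-methyl-2-vinyloxirane (racemic)
Product: 17 (2R)-2-methylbut-3-ene-1,2-diol, via hydrogen carbonate 16 (not isolated)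
Conditions: Pd2(dba)3·CHCl3 (1 mol %), (S,S)-DACH-phenyl Trost ligand (3 mol %), NaHCO3 (1 equiv), Et3B (1 mol %), CH2Cl2/H2O, rt
Reagents that add atoms: sodium hydrogencarbonate, [Na+].OC([O-])=O
Why: Palladium-catalysed dynamic kinetic asymmetric transformation of a vinyl epoxide (Trost asymmetric allylic alkylation with an oxygen nucleophile): the π-allyl complexes from both epoxide enantiomers interconvert, and boron-templated hydrogencarbonate attacks the tertiary terminus of the one matched to the ligand to give 16, which loses CO2 to the R tertiary alcohol.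

Step 12
Reactants: 14 [(4S,6S)-6-[(tert-butyldimethylsilyl)oxy]-4-(penta-1,4-dien-2-yl)cyclohex-1-en-1-yl]methanol; 17 (2R)-2-methylbut-3-ene-1,2-diol
Product: 18 (2R,3E)-6-[(1S,5S)-5-[(tert-butyldimethylsilyl)oxy]-4-(hydroxymethyl)cyclohex-3-en-1-yl]-2-methylhepta-3,6-diene-1,2-diol
Conditions: 17 (3 equiv), second-generation Hoveyda–Grubbs catalyst RuCl2(H2IMes)(=CH-C6H4-2-OiPr) (5 mol %), 1,4-benzoquinone (10 mol %), CH2Cl2, 40 °C
Reagents that add atoms: none
Why: Cross-metathesis of the only monosubstituted alkene of 14 with a tertiary allylic alcohol used in excess (a partner that homodimerises slowly); the quaternary allylic carbon enforces the E geometry, the 1,1-disubstituted and ring alkenes stay inert, and benzoquinone suppresses migration of the skipped diene.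

Step 13
Reactants: 18 (2R,3E)-6-[(1S,5S)-5-[(tert-butyldimethylsilyl)oxy]-4-(hydroxymethyl)cyclohex-3-en-1-yl]-2-methylhepta-3,6-diene-1,2-diol
Product: 19 [(4S,6S)-6-[(tert-butyldimethylsilyl)oxy]-4-[(4E,6R)-6-hydroxy-6-methyl-7-(2-methylpropanoyloxy)hepta-1,4-dien-2-yl]cyclohex-1-en-1-yl]methyl 2-methylpropanoate
Conditions: isobutyryl chloride (2.5 equiv), pyridine (6 equiv), CH2Cl2, 0 °C
Reagents that add atoms: isobutyryl chloride, CC(C)C(=O)Cl
Why: Acylation with an acid chloride and pyridine distinguishes the hydroxyl classes: both primary alcohols are esterified, the tertiary alcohol does not react without a nucleophilic catalyst, and the secondary one is silylated.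

Step 14
Reactants: 19 [(4S,6S)-6-[(tert-butyldimethylsilyl)oxy]-4-[(4E,6R)-6-hydroxy-6-methyl-7-(2-methylpropanoyloxy)hepta-1,4-dien-2-yl]cyclohex-1-en-1-yl]methyl 2-methylpropanoate
Product: 20 [(4S,6S)-6-hydroxy-4-[(4E,6R)-6-hydroxy-6-methyl-7-(2-methylpropanoyloxy)hepta-1,4-dien-2-yl]cyclohex-1-en-1-yl]methyl 2-methylpropanoate
Conditions: HF·pyridine, pyridine, THF, 0 °C to rt
Reagents that add atoms: none
Why: Fluoride cleavage of the secondary TBS ether under pyridine-buffered, non-basic conditions, so that the neighbouring primary ester should not migrate to the liberated hydroxyl and the tertiary allylic alcohol should not ionise.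

**Compound list**

1 | 5,6-dihydro-2H-pyran-2-one | O=C1C=CCCO1 | starting material
2 | isopropenylboronic acid pinacol ester | C=C(C)B1OC(C)(C)C(C)(C)O1 | starting material
3 | (4R)-4-(prop-1-en-2-yl)tetrahydro-2H-pyran-2-one | C=C(C)[C@H]1CC(=O)OCC1 | intermediate
4 | (4R)-4-(prop-1-en-2-yl)tetrahydro-2H-pyran-2-ol (both anomers) | C=C(C)[C@H]1CC(O)OCC1 | intermediate
5 | (3R)-5-hydroxy-3-(prop-1-en-2-yl)pentanal (open form of 4, not isolated) | C=C(C)[C@H](CCO)CC=O | intermediate
6 | (3S)-3-(prop-1-en-2-yl)hex-5-en-1-ol | C=C(C)[C@H](CCO)CC=C | intermediate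
7 | (3S)-3-(prop-1-en-2-yl)hex-5-enal | C=C(C)[C@H](CC=O)CC=C | intermediate
8 | (E)-but-2-enal (crotonaldehyde) | C/C=C/C=O | starting material
9 | (2E,5S)-5-(prop-1-en-2-yl)hept-2-enedial | C=C(C)[C@@H](C/C=C/C=O)CC=O | intermediate
10 | (4S,6S)-6-hydroxy-4-(prop-1-en-2-yl)cyclohex-1-ene-1-carbaldehyde | C=C(C)[C@H]1CC=C(C=O)[C@@H](O)C1 | intermediate
11 | (4S,6S)-6-[(tert-butyldimethylsilyl)oxy]-4-(prop-1-en-2-yl)cyclohex-1-ene-1-carbaldehyde | C=C(C)[C@H]1CC=C(C=O)[C@@H](O[Si](C)(C)C(C)(C)C)C1 | intermediate
12 | (4S,6S)-6-[(tert-butyldimethylsilyl)oxy]-4-(3-chloroprop-1-en-2-yl)cyclohex-1-ene-1-carbaldehyde | C=C(CCl)[C@H]1CC=C(C=O)[C@@H](O[Si](C)(C)C(C)(C)C)C1 | intermediate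
13 | (4S,6S)-6-[(tert-butyldimethylsilyl)oxy]-4-(penta-1,4-dien-2-yl)cyclohex-1-ene-1-carbaldehyde | C=CCC(=C)[C@H]1CC=C(C=O)[C@@H](O[Si](C)(C)C(C)(C)C)C1 | intermediate
14 | [(4S,6S)-6-[(tert-butyldimethylsilyl)oxy]-4-(penta-1,4-dien-2-yl)cyclohex-1-en-1-yl]methanol | C=CCC(=C)[C@H]1CC=C(CO)[C@@H](O[Si](C)(C)C(C)(C)C)C1 | intermediate
15 | 2-methyl-2-vinyloxirane (racemic) | C=CC1(C)CO1 | starting material
16 | (2R)-1-hydroxy-2-methylbut-3-en-2-yl hydrogen carbonate (not isolated) | C=C[C@@](C)(OC(=O)O)CO | intermediate
17 | (2R)-2-methylbut-3-ene-1,2-diol | C=C[C@@](C)(O)CO | intermediate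
18 | (2R,3E)-6-[(1S,5S)-5-[(tert-butyldimethylsilyl)oxy]-4-(hydroxymethyl)cyclohex-3-en-1-yl]-2-methylhepta-3,6-diene-1,2-diol | C=C(C/C=C/[C@@](C)(O)CO)[C@H]1CC=C(CO)[C@@H](O[Si](C)(C)C(C)(C)C)C1 | intermediate
19 | [(4S,6S)-6-[(tert-butyldimethylsilyl)oxy]-4-[(4E,6R)-6-hydroxy-6-methyl-7-(2-methylpropanoyloxy)hepta-1,4-dien-2-yl]cyclohex-1-en-1-yl]methyl 2-methylpropanoate | C=C(C/C=C/[C@@](C)(O)COC(=O)C(C)C)[C@H]1CC=C(COC(=O)C(C)C)[C@@H](O[Si](C)(C)C(C)(C)C)C1 | intermediate
20 | [(4S,6S)-6-hydroxy-4-[(4E,6R)-6-hydroxy-6-methyl-7-(2-methylpropanoyloxy)hepta-1,4-dien-2-yl]cyclohex-1-en-1-yl]methyl 2-methylpropanoate (CNP0599657.1) | C=C(C/C=C/[C@@](C)(O)COC(=O)C(C)C)[C@H]1CC=C(COC(=O)C(C)C)[C@@H](O)C1 | target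

**Step count**

Total: 14 steps. Longest linear sequence: 13 steps (steps 1–10 and 12–14); the diol fragment 17 takes one step (step 11).

**Steps most likely to fail**

Step 6. The resident C5 stereocentre and the proline catalyst may oppose each other in the aldol transition state, so that the aldehyde face is poorly discriminated and both carbinol epimers form. The fallback sets out from 9 and returns at 20; it resets the carbinol under substrate control and needs no protecting group.
- Closure of 9 with racemic proline and imidazole, without regard to the carbinol configuration, gives the C6-epimeric hydroxy enal F1.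
- Luche reduction gives the diol F2, and isobutyryl chloride with 2,4,6-collidine at −78 °C acylates only the primary hydroxyl to give the monoester F3.
- Oxidation of the remaining secondary allylic alcohol with MnO2 merges both epimers in the enone F4, a carvone-type 5-substituted cyclohex-2-enone.
- Ca(OCl)2/CO2 chlorinates the isopropenyl methyl to give the chloride F5, and Stille coupling with tributyl(vinyl)stannane gives the dienyl enone F6.
- Luche reduction, by axial hydride delivery as in the reduction of carvone to cis-carveol, should give the cis alcohol F7.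
- Cross-metathesis of F7 with the mono-isobutyrate F8, made from 17 and isobutyryl chloride, then gives 20.

Step 12. Slow engagement of the hindered tertiary allylic alcohol may let 14 homodimerise, and ruthenium hydride species from catalyst decay may move the skipped diene into conjugation. The fallback sets out from 12 (with 17) and returns at 18, bypassing steps 9, 10 and 12; the metathesis is moved to the small fragment and the skipped diene is made by the C–C coupling itself.
- Cross-metathesis of 17 with vinylboronic acid pinacol ester (same ruthenium catalyst) gives the (E)-alkenylboronate F9.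
- Suzuki–Miyaura coupling of F9 with the allylic chloride 12 (Pd(PPh3)4, K3PO4, THF/H2O, 50 °C) gives the enal diol F10.
- Luche reduction of F10 gives 18.

Step 8. HOCl may fail to discriminate on the functionalised enal: chlorohydrin formation at the isopropenyl group, oxidation of the formyl group or partial loss of the silyl ether may compete with the ene chlorination. The fallback sets out from 7 and returns at 13; the C–H chlorination is moved ahead of ring formation, where the isopropenyl group is the only electron-rich alkene and neither enal nor silyl ether is present.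
- Ca(OCl)2/CO2 converts 7 into the chloro aldehyde F11, and cross-metathesis with crotonaldehyde 8 gives the chloro dial F12.
- Stille vinylation is carried out before the amine-catalysed step, so that imidazole is not alkylated by the allylic chloride, and gives the dienyl dial F13.
- The proline/imidazole closure of step 6 applied to F13 gives the hydroxy enal F14, and silylation as in step 7 gives 13.

**Further compounds**

F1 | step 6 | (4S,6RS)-6-hydroxy-4-(prop-1-en-2-yl)cyclohex-1-ene-1-carbaldehyde (both C6 epimers) | C=C(C)[C@H]1CC=C(C=O)C(O)C1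
F2 | step 6 | (1RS,5S)-2-(hydroxymethyl)-5-(prop-1-en-2-yl)cyclohex-2-en-1-ol | C=C(C)[C@H]1CC=C(CO)C(O)C1
F3 | step 6 | [(4S,6RS)-6-hydroxy-4-(prop-1-en-2-yl)cyclohex-1-en-1-yl]methyl 2-methylpropanoate | C=C(C)[C@H]1CC=C(COC(=O)C(C)C)C(O)C1
F4 | step 6 | [(4S)-6-oxo-4-(prop-1-en-2-yl)cyclohex-1-en-1-yl]methyl 2-methylpropanoate | C=C(C)[C@H]1CC=C(COC(=O)C(C)C)C(=O)C1
F5 | step 6 | [(4S)-4-(3-chloroprop-1-en-2-yl)-6-oxocyclohex-1-en-1-yl]methyl 2-methylpropanoate | C=C(CCl)[C@H]1CC=C(COC(=O)C(C)C)C(=O)C1
F6 | step 6 | [(4S)-6-oxo-4-(penta-1,4-dien-2-yl)cyclohex-1-en-1-yl]methyl 2-methylpropanoate | C=CCC(=C)[C@H]1CC=C(COC(=O)C(C)C)C(=O)C1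
F7 | step 6 | [(4S,6S)-6-hydroxy-4-(penta-1,4-dien-2-yl)cyclohex-1-en-1-yl]methyl 2-methylpropanoate | C=CCC(=C)[C@H]1CC=C(COC(=O)C(C)C)[C@@H](O)C1
F8 | step 6 | (2R)-2-hydroxy-2-methylbut-3-en-1-yl 2-methylpropanoate | C=C[C@@](C)(O)COC(=O)C(C)C
F9 | step 12 | (2R,3E)-2-methyl-4-(4,4,5,5-tetramethyl-1,3,2-dioxaborolan-2-yl)but-3-ene-1,2-diol | CC1(C)OB(/C=C/[C@@](C)(O)CO)OC1(C)C
F10 | step 12 | (4S,6S)-6-[(tert-butyldimethylsilyl)oxy]-4-[(4E,6R)-6,7-dihydroxy-6-methylhepta-1,4-dien-2-yl]cyclohex-1-ene-1-carbaldehyde | C=C(C/C=C/[C@@](C)(O)CO)[C@H]1CC=C(C=O)[C@@H](O[Si](C)(C)C(C)(C)C)C1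
F11 | step 8 | (3S)-3-(3-chloroprop-1-en-2-yl)hex-5-enal | C=C(CCl)[C@H](CC=O)CC=C
F12 | step 8 | (2E,5S)-5-(3-chloroprop-1-en-2-yl)hept-2-enedial | C=C(CCl)[C@@H](C/C=C/C=O)CC=O
F13 | step 8 | (2E,5S)-5-(penta-1,4-dien-2-yl)hept-2-enedial | C=CCC(=C)[C@@H](C/C=C/C=O)CC=O
F14 | step 8 | (4S,6S)-6-hydroxy-4-(penta-1,4-dien-2-yl)cyclohex-1-ene-1-carbaldehyde | C=CCC(=C)[C@H]1CC=C(C=O)[C@@H](O)C1
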